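**Assumption.** The target is taken as drawn: it has no stereocentre, and no configuration is specified for the hindered C3–C7 axis. Every intermediate in which C7 is sp3 is racemic. Ring A is numbered C1 (methyl), C2 (arylethynyl), C3 (bears C7), C4 (4-hydroxyphenyl), C5-H, C6-H.

## Analysis of the target

Selaginellin A is built on one benzene ring (ring A) that carries four contiguous substituents. These are a methyl group at C1, a (4-hydroxyphenyl)ethynyl group at C2, the diaryl-substituted carbon C7 at C3 and a 4-hydroxyphenyl group at C4. C7 is sp2: it bears a phenyl ring and is doubly bonded to a cyclohexa-2,5-dienone, which makes it a fuchsone-type quinone methide. There is no stereocentre, and the exocyclic C7=C bond has no geometric isomers because the dienone ring is symmetric. The sensitive groups are the quinone methide (an electrophile at C7), the two free phenols and the electron-rich diarylalkyne, which reacts with electrophiles and with reducing agents. The difficulty is the 1,2,3,4-substitution of ring A, with the bulkiest group at C3 squeezed between an sp and an sp2 substituent; aromatic substitution on a preformed ring cannot set this pattern. The quinone methide also has to appear last. The strategy rests on the fact that C2 and C4 are meta to each other and flank C3. If both are read as oxygen-bearing carbons, ring A is a 2-substituted resorcinol with a methyl group ortho to one oxygen. A vinylketene and siloxyalkyne benzannulation delivers this pattern with the two oxygens chemically different.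

## Retrosynthetic reasoning

**25 to 24.** The C7=C bond of the quinone methide is taken back to C7–H and a phenol, which gives leuco triphenol 24. A methine is the smallest group C7 can carry while C2 and C4 are being elaborated. A carbinol or ketone at C7 would crowd both handles further and would put an oxygen nucleophile next to the C2 alkyne. The forward reaction is a hydride abstraction from C7 by a high-potential quinone, followed by loss of the phenolic proton.

**24 to 23.** The three O–H bonds are traced to methyl ethers in 23. Methyl is the one phenol protection that survives organolithium reagents, light, triflating agents, fluoride and palladium catalysis. Forward, a boron trihalide has to cleave all three without touching the alkyne.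

**23 to 21 and 22.** The C4–aryl bond is cut as a Suzuki–Miyaura coupling of aryl triflate 21 with boronic acid 22. Triflate 21 comes from phenol 20, and 20 from silyl ether 19 by fluoride cleavage. The C4 oxygen is thus released only after C2 has been dealt with.

**19 to 17 and 18.** The C2–C(sp) bond is cut as a Sonogashira coupling of triflate 17 with alkyne 18. Triflate 17 comes from phenol 16, whose only free hydroxyl sits at C2. The difference between OH at C2 and O-silyl at C4 fixes the order of the two couplings without any protecting-group step.

**16 to 11 and 7 (key disconnection).** Ring A is cut at C5–C6, C2–C3, C4–C5 and C1–C2. The fragments are diazoketone 11, which supplies C1, C2, C5, C6 and the methyl group, and siloxyalkyne 7, which supplies C3, C4, C7 and two aryl rings. This is the only cut that makes the crowded C2–C3–C4 array in one operation from unhindered, acyclic partners. Forward, the ketene 12 from 11 has to add to 7 with the benzhydryl-bearing carbon at the ketene carbonyl carbon, and the adduct 13 has to reorganise to the phenol.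

**7 to 4, 2, 3 and 1.** The O–C(sp) bond of 7 is cut to ynolate 6, which comes from acetylide 5 of terminal alkyne 4 by oxygen transfer from a lithium alkyl peroxide. An ester homologation would reach the same ynolate, but it would expose a doubly benzylic hydrogen next to an ester carbonyl to a lithium carbenoid and amide bases. In the acetylide route that hydrogen sits in species that are already anionic. Alkyne 4 is cut at the C7–C(sp) bond to benzhydryl chloride 2 and Grignard reagent 3; chloride 2 comes from commercial alcohol 1.

**11 to 8.** The diazo group is traced to the methyl group of enone 8 by an activated (trifluoroacetyl) diazo transfer through 9 and 10.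

## Alternatives that were turned down

**Alternative 1:** The C7=C(quinoid) and C7–phenyl bonds are cut. The precursor is α-diazoketone A2, which already contains the finished ring A. On heating, a Wolff shift moves the phenyl group onto C7 and gives diarylketene A3. 1,4-Benzoquinone A4 then adds across the ketene C=C bond at one of its carbonyl groups, and decarboxylation leaves the di-O-methyl quinone methide A1.
- For: C7 arrives at its final oxidation level, so no dehydrogenation is needed, and the quinoid ring comes from a cheap reagent. On this point it is stronger than the chosen route, which needs step 12.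
- Against: it does not address ring A at all; the tetrasubstituted arene still has to be made, and then acylated and diazotised at a hindered benzylic carbon. The carbene and the ketene are generated next to the C2 alkyne, so intramolecular carbene–alkyne and ketene–alkyne reactions compete with the bimolecular step. The ketene carbon is shielded by two ortho substituents.
- Comparison: the chosen strategy spends its key step on the substitution pattern of ring A, which is the real problem, and keeps C7 as a small, inert methine until the end.

**Alternative 2:** Ring A is cut at C1–C6 and C3–C4. A Lewis acid of tetravalent titanium condenses bis(silyl enol ether) A6 with β-ketoacetal A7 to give acylphenol A5.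
- For: this is the shortest access to ring A. The C4 aryl group is already in place, which saves the steps 8 to 10 of the chosen route, and C7 is a ketone, so aryl addition and ionisation could give the quinone methide without a separate oxidation. On step count it is clearly stronger.
- Against: the orientation depends on the diene distinguishing an acetal carbon from an electron-rich, poorly electrophilic aryl ketone, and the C3–C4 bond must form between two fully substituted carbons. Later an aryl nucleophile has to add to a benzophenone flanked by an alkyne and an aryl ring, and the resulting alkoxide sits next to the C2 alkyne, onto which it can cyclise.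
- Comparison: the chosen strategy offers a regiochemistry fixed by the polarisation of 7 and avoids any addition to a hindered C7 carbonyl.

**Alternative 3:** Ring A is cut at C4–C5 and C2–C3. A zerovalent palladium catalyst couples tertiary propargylic carbonate A9 in SN2' fashion with (1Z,3E)-dienynylboronate A10. The dienylallene A11 closes by 6π electrocyclisation and tautomerises to triarylmethane A8, which has the constitution of compound 23.
- For: it is the most convergent plan. All aryl groups and the alkyne are in place before ring A forms, and no cross-coupling at a hindered position is needed; here it is stronger than the chosen route.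
- Against: A10 needs a Z-alkenylboronate of defined geometry next to an enyne, which takes several steps and can isomerise. The 6π closure has to bond the central allene carbon, which carries the diarylmethylidene group. The final aromatisation is a formal 1,3-hydrogen shift that is not thermally allowed and needs an added acid or base.
- Comparison: the chosen strategy uses two simple fragments without geometric demands beyond a commercial E-enone, and every bond is made by a step of well-understood selectivity.

Key step: step 5

## Route

Step 1
Reactants: 1 (4-methoxyphenyl)(phenyl)methanol (racemic)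
Product: 2 1-[chloro(phenyl)methyl]-4-methoxybenzene (racemic)
Conditions: SOCl2, CH2Cl2, 0 → 25 °C; used crude
Reagents that add atoms: thionyl chloride, ClS(Cl)=O
Why: Deoxychlorination of an ionisable benzhydrol through its chlorosulfite; the 4-methoxy group stabilises the benzhydryl cation. The chloride is moisture-sensitive and is taken on without purification.

Step 2
Reactants: 2 1-[chloro(phenyl)methyl]-4-methoxybenzene; 3 ethynylmagnesium bromide
Product: 4 1-methoxy-4-(1-phenylprop-2-yn-1-yl)benzene (racemic)
Conditions: HC≡CMgBr (3 equiv), THF, 0 → 40 °C, slow addition of 2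
Reagents that add atoms: none
Why: SN1-type alkylation of an alkynyl Grignard reagent; the magnesium halide assists ionisation of 2 and the acetylide carbon captures the cation. The excess of 3 keeps the product acetylide from being alkylated a second time.

Step 3
Reactants: 4 1-methoxy-4-(1-phenylprop-2-yn-1-yl)benzene
Product: 7 triisopropyl{[3-(4-methoxyphenyl)-3-phenylprop-1-yn-1-yl]oxy}silane (racemic), via lithium acetylide 5 (not isolated), via lithium ynolate 6 (not isolated)
Conditions: n-BuLi (1.05 equiv), THF, −78 °C; LiOOt-Bu (from t-BuOOH and LiN(SiMe3)2), −78 → 0 °C; i-Pr3SiOTf, −78 °C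
Reagents that add atoms: tert-butyl hydroperoxide, CC(C)(C)OO; triisopropylsilyl trifluoromethanesulfonate, CC(C)[Si](OS(=O)(=O)C(F)(F)F)(C(C)C)C(C)C
Why: Kinetic deprotonation at the sp C–H gives 5, electrophilic oxygen transfer from the lithium peroxide gives ynolate 6 (oxidation of a lithium acetylide), and the bulky silyl triflate silylates 6 on oxygen and not on carbon. The benzhydryl hydrogen is not at risk because 5 and 6 are already anions.

Step 4
Reactants: 8 (E)-pent-3-en-2-one
Product: 11 (E)-1-diazopent-3-en-2-one, via lithium enolate 9 (not isolated), via trifluoroacetyl diketone 10 (not isolated)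
Conditions: LiN(SiMe3)2, THF, −78 °C; CF3CO2CH2CF3; aq HCl wash, crude taken on; MsN3, Et3N, H2O, MeCN, 25 °C
Reagents that add atoms: methanesulfonyl azide, CS(=O)(=O)N=[N+]=[N-]; 2,2,2-trifluoroethyl trifluoroacetate, O=C(OCC(F)(F)F)C(F)(F)F (its acyl group stays only in 10)
Why: Detrifluoroacetylative diazo transfer; the kinetic cross-conjugated enolate 9 is acylated at the methyl carbon, and diketone 10 is acidic enough for amine-mediated diazo transfer, after which the trifluoroacetyl group leaves on the sulfonamide nitrogen. The E double bond is not touched.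

Step 5
Reactants: 11 (E)-1-diazopent-3-en-2-one; 7 triisopropyl{[3-(4-methoxyphenyl)-3-phenylprop-1-yn-1-yl]oxy}silane
Product: 16 2-[(4-methoxyphenyl)(phenyl)methyl]-6-methyl-3-(triisopropylsilyloxy)phenol (racemic), via propenylketene 12 (not isolated), via vinylcyclobutenone 13 (not isolated), via dienylketene 14 (not isolated), via cyclohexadienone 15 (not isolated)
Conditions: hν (300 nm), degassed ClCH2CH2Cl, 25 °C, slow addition of 11 (1.5 equiv) to 7; then 80 °C
Reagents that add atoms: none
Why: Light at 300 nm is absorbed only by 11, which loses nitrogen and undergoes Wolff rearrangement (the propenyl group migrates to the former diazo carbon, forming C5–C6) to give ketene 12. The nucleophilic, benzhydryl-bearing alkyne carbon of 7 adds to the ketene carbonyl carbon and the oxygen-bearing carbon closes onto the ketene α-carbon, a (2+2) cycloaddition that forms C2–C3 and C4–C5 and gives cyclobutenone 13. On heating, 13 opens by a reversible 4π conrotatory electrocyclic reaction to dienylketene 14, and only the isomer with the ketene and the propenyl group cis can react further. Ring A is closed by a thermal 6π disrotatory electrocyclisation between the ketene carbon and the methyl-bearing alkene carbon (C1–C2), and enolisation of cyclohexadienone 15 gives phenol 16. The closest known reaction is the photochemical Danheiser benzannulation of unsaturated α-diazoketones with siloxyalkynes. No lasting stereocentre is made: C7 is already racemic and the sp3 centres of 13 and 15 disappear on aromatisation. The step needs regioselectivity in the (2+2) event, and the polarisation of the O–C≡C unit secures it, giving the order methyl, hydroxyl, benzhydryl, silyloxy. It also needs the ketene to be captured faster than it dimerises, which the slow addition of 11 should ensure.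

Step 6
Reactants: 16 2-[(4-methoxyphenyl)(phenyl)methyl]-6-methyl-3-(triisopropylsilyloxy)phenol
Product: 17 2-[(4-methoxyphenyl)(phenyl)methyl]-6-methyl-3-(triisopropylsilyloxy)phenyl trifluoromethanesulfonate (racemic)
Conditions: Tf2O, pyridine, CH2Cl2, 0 → 25 °C
Reagents that add atoms: trifluoromethanesulfonic anhydride, O=S(=O)(OS(=O)(=O)C(F)(F)F)C(F)(F)F
Why: O-Sulfonylation of a 2,6-disubstituted phenol; the pyridine-activated anhydride is small enough to reach the hindered oxygen. The silyl ether and the methyl ether are inert.

Step 7
Reactants: 17 2-[(4-methoxyphenyl)(phenyl)methyl]-6-methyl-3-(triisopropylsilyloxy)phenyl trifluoromethanesulfonate; 18 1-ethynyl-4-methoxybenzene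
Product: 19 triisopropyl{2-[(4-methoxyphenyl)(phenyl)methyl]-3-[(4-methoxyphenyl)ethynyl]-4-methylphenoxy}silane (racemic)
Conditions: PdCl2(MeCN)2 (5 mol %), XPhos (15 mol %), Cs2CO3, MeCN, 80 °C, slow addition of 18
Reagents that add atoms: none
Why: Copper-free Sonogashira coupling; the bulky, electron-rich biarylphosphine gives a monoligated zerovalent palladium species that can insert into the hindered C2–O bond. Leaving out copper and adding 18 slowly suppresses alkyne dimerisation.

Step 8
Reactants: 19 triisopropyl{2-[(4-methoxyphenyl)(phenyl)methyl]-3-[(4-methoxyphenyl)ethynyl]-4-methylphenoxy}silane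
Product: 20 2-[(4-methoxyphenyl)(phenyl)methyl]-3-[(4-methoxyphenyl)ethynyl]-4-methylphenol (racemic)
Conditions: Bu4NF, THF, 0 °C; H2O
Reagents that add atoms: none
Why: Fluoride attacks silicon and releases the phenoxide (desilylation driven by the Si–F bond). The phenol is meta to the alkyne, so it cannot cyclise onto it.

Step 9
Reactants: 20 2-[(4-methoxyphenyl)(phenyl)methyl]-3-[(4-methoxyphenyl)ethynyl]-4-methylphenol
Product: 21 2-[(4-methoxyphenyl)(phenyl)methyl]-3-[(4-methoxyphenyl)ethynyl]-4-methylphenyl trifluoromethanesulfonate (racemic)
Conditions: PhNTf2, Et3N, DMAP (cat.), CH2Cl2, 25 °C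
Reagents that add atoms: N-phenylbis(trifluoromethanesulfonimide), O=S(=O)(N(c1ccccc1)S(=O)(=O)C(F)(F)F)C(F)(F)F
Why: Phenol triflation with a mild triflyl donor, chosen over the anhydride so that the electron-rich diarylalkyne meets no strong electrophile.

Step 10
Reactants: 21 2-[(4-methoxyphenyl)(phenyl)methyl]-3-[(4-methoxyphenyl)ethynyl]-4-methylphenyl trifluoromethanesulfonate; 22 (4-methoxyphenyl)boronic acid
Product: 23 4'-methoxy-2-[(4-methoxyphenyl)(phenyl)methyl]-3-[(4-methoxyphenyl)ethynyl]-4-methyl-1,1'-biphenyl (racemic)
Conditions: Pd(OAc)2 (5 mol %), SPhos (10 mol %), K3PO4, toluene/H2O, 90 °C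
Reagents that add atoms: none
Why: Suzuki–Miyaura coupling of an ortho-substituted aryl triflate; the biarylphosphine promotes oxidative addition and reductive elimination next to the benzhydryl group. The internal alkyne is a spectator.

Step 11
Reactants: 23 4'-methoxy-2-[(4-methoxyphenyl)(phenyl)methyl]-3-[(4-methoxyphenyl)ethynyl]-4-methyl-1,1'-biphenyl
Product: 24 4-[{4'-hydroxy-3-[(4-hydroxyphenyl)ethynyl]-4-methyl-[1,1'-biphenyl]-2-yl}(phenyl)methyl]phenol (racemic)
Conditions: BBr3 (9 equiv), CH2Cl2, −78 → 0 °C; then H2O
Reagents that add atoms: none
Why: Lewis acid demethylation; the boron halide coordinates each ether oxygen and bromide removes the methyl group by SN2, and hydrolysis of the aryl borates frees the three phenols. Low temperature limits addition to the internal diarylalkyne.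

Step 12
Reactants: 24 4-[{4'-hydroxy-3-[(4-hydroxyphenyl)ethynyl]-4-methyl-[1,1'-biphenyl]-2-yl}(phenyl)methyl]phenol
Product: 25 selaginellin A
Conditions: DDQ (1.05 equiv), 1,4-dioxane, 25 °C
Reagents that add atoms: none
Why: Dehydrogenation of a 4-hydroxytriarylmethane to a fuchsone; the quinone removes hydride from C7, whose cation is stabilised by the para-hydroxyphenyl ring, and loss of the phenol proton gives the quinone methide. The other two phenols have no para C–H to lose, and the racemic centre at C7 is destroyed here.

## Compound list

1 | (4-methoxyphenyl)(phenyl)methanol (racemic) | COc1ccc(cc1)C(O)c1ccccc1 | starting material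
2 | 1-[chloro(phenyl)methyl]-4-methoxybenzene (racemic) | COc1ccc(cc1)C(Cl)c1ccccc1 | intermediate
3 | ethynylmagnesium bromide | C#C[Mg]Br | starting material
4 | 1-methoxy-4-(1-phenylprop-2-yn-1-yl)benzene (racemic) | C#CC(c1ccccc1)c1ccc(OC)cc1 | intermediate
5 | [3-(4-methoxyphenyl)-3-phenylprop-1-yn-1-yl]lithium (racemic) | [Li]C#CC(c1ccccc1)c1ccc(OC)cc1 | intermediate
6 | lithium 3-(4-methoxyphenyl)-3-phenylprop-1-yn-1-olate (racemic) | [Li]OC#CC(c1ccccc1)c1ccc(OC)cc1 | intermediate
7 | triisopropyl{[3-(4-methoxyphenyl)-3-phenylprop-1-yn-1-yl]oxy}silane (racemic) | CC(C)[Si](OC#CC(c1ccccc1)c1ccc(OC)cc1)(C(C)C)C(C)C | intermediate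
8 | (E)-pent-3-en-2-one | C/C=C/C(C)=O | starting material
9 | lithium (3E)-penta-1,3-dien-2-olate | C/C=C/C(=C)O[Li] | intermediate
10 | (E)-1,1,1-trifluorohept-5-ene-2,4-dione | C/C=C/C(=O)CC(=O)C(F)(F)F | intermediate
11 | (E)-1-diazopent-3-en-2-one | C/C=C/C(=O)C=[N+]=[N-] | intermediate
12 | (E)-penta-1,3-dien-1-one (propenylketene) | C/C=C/C=C=O | intermediate
13 | 2-[(4-methoxyphenyl)(phenyl)methyl]-4-[(E)-prop-1-en-1-yl]-3-(triisopropylsilyloxy)cyclobut-2-en-1-one (racemic, both diastereomers) | C/C=C/C1C(=O)C(C(c2ccccc2)c2ccc(OC)cc2)=C1O[Si](C(C)C)(C(C)C)C(C)C | intermediate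
14 | (3E,5E)-2-[(4-methoxyphenyl)(phenyl)methyl]-3-(triisopropylsilyloxy)hepta-1,3,5-trien-1-one (racemic) | O=C=C(C(c1ccccc1)c1ccc(OC)cc1)/C(O[Si](C(C)C)(C(C)C)C(C)C)=C\C=C\C | intermediate
15 | 2-[(4-methoxyphenyl)(phenyl)methyl]-6-methyl-3-(triisopropylsilyloxy)cyclohexa-2,4-dien-1-one (racemic, both diastereomers) | CC1C=CC(O[Si](C(C)C)(C(C)C)C(C)C)=C(C(c2ccccc2)c2ccc(OC)cc2)C1=O | intermediate
16 | 2-[(4-methoxyphenyl)(phenyl)methyl]-6-methyl-3-(triisopropylsilyloxy)phenol (racemic) | Cc1ccc(O[Si](C(C)C)(C(C)C)C(C)C)c(C(c2ccccc2)c2ccc(OC)cc2)c1O | intermediate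
17 | 2-[(4-methoxyphenyl)(phenyl)methyl]-6-methyl-3-(triisopropylsilyloxy)phenyl trifluoromethanesulfonate (racemic) | Cc1ccc(O[Si](C(C)C)(C(C)C)C(C)C)c(C(c2ccccc2)c2ccc(OC)cc2)c1OS(=O)(=O)C(F)(F)F | intermediate
18 | 1-ethynyl-4-methoxybenzene | C#Cc1ccc(OC)cc1 | starting material
19 | triisopropyl{2-[(4-methoxyphenyl)(phenyl)methyl]-3-[(4-methoxyphenyl)ethynyl]-4-methylphenoxy}silane (racemic) | Cc1ccc(O[Si](C(C)C)(C(C)C)C(C)C)c(C(c2ccccc2)c2ccc(OC)cc2)c1C#Cc1ccc(OC)cc1 | intermediate
20 | 2-[(4-methoxyphenyl)(phenyl)methyl]-3-[(4-methoxyphenyl)ethynyl]-4-methylphenol (racemic) | Cc1ccc(O)c(C(c2ccccc2)c2ccc(OC)cc2)c1C#Cc1ccc(OC)cc1 | intermediate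
21 | 2-[(4-methoxyphenyl)(phenyl)methyl]-3-[(4-methoxyphenyl)ethynyl]-4-methylphenyl trifluoromethanesulfonate (racemic) | Cc1ccc(OS(=O)(=O)C(F)(F)F)c(C(c2ccccc2)c2ccc(OC)cc2)c1C#Cc1ccc(OC)cc1 | intermediate
22 | (4-methoxyphenyl)boronic acid | COc1ccc(cc1)B(O)O | starting material
23 | 4'-methoxy-2-[(4-methoxyphenyl)(phenyl)methyl]-3-[(4-methoxyphenyl)ethynyl]-4-methyl-1,1'-biphenyl (racemic) | Cc1ccc(-c2ccc(OC)cc2)c(C(c2ccccc2)c2ccc(OC)cc2)c1C#Cc1ccc(OC)cc1 | intermediate
24 | 4-[{4'-hydroxy-3-[(4-hydroxyphenyl)ethynyl]-4-methyl-[1,1'-biphenyl]-2-yl}(phenyl)methyl]phenol (racemic) | Cc1ccc(-c2ccc(O)cc2)c(C(c2ccccc2)c2ccc(O)cc2)c1C#Cc1ccc(O)cc1 | intermediate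
25 | selaginellin A, 4-[{4'-hydroxy-3-[(4-hydroxyphenyl)ethynyl]-4-methyl-[1,1'-biphenyl]-2-yl}(phenyl)methylidene]cyclohexa-2,5-dien-1-one | Cc1ccc(-c2ccc(O)cc2)c(C(=C2C=CC(=O)C=C2)c2ccccc2)c1C#Cc1ccc(O)cc1 | target

## Step count and least certain steps

Total step count: 12. Longest linear sequence: 11 steps (from 1 through steps 1, 2, 3 and 5 to 12); step 4 is a one-step side branch.

**Step 5 (key step).** The nucleophilic carbon of 7 carries a bulky secondary group, so capture of ketene 12 may be slow and the ketene may dimerise or react with remaining diazoketone; the crowded cyclobutenone 13 may also reopen sluggishly. Fallback: generate the same ketene thermally, without light. (E)-Pent-3-enoyl chloride F1, made from the commercial acid with oxalyl chloride, is added slowly together with Et3N to siloxyalkyne 7 in toluene at 25 °C. Dehydrochlorination gives 12 at a low stationary concentration, the route is rejoined at cyclobutenone 13, and heating to 110 °C carries it to 16.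

**Step 3.** Oxygen transfer to the acetylide may be incomplete, and the bases present may shift the propargylic hydrogen to give an allene before or after silylation. Fallback: set out from chloride 2 and build the ynolate from an ester in which the benzhydryl hydrogen is β to the carbonyl and not acidic. ZnCl2-catalysed SN1 alkylation of 1-ethoxy-1-(trimethylsilyloxy)ethene with 2 gives ethyl 3-(4-methoxyphenyl)-3-phenylpropanoate F2. Two successive enolate brominations (LiN(SiMe3)2, then 1,2-dibromotetrachloroethane) give ethyl 2,2-dibromo-3-(4-methoxyphenyl)-3-phenylpropanoate F3. Double bromine–lithium exchange with t-BuLi (4 equiv, THF, −78 → 0 °C) and loss of ethoxide give ynolate 6, which is silylated as in step 3 to 7.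

**Step 7.** Oxidative addition into the di-ortho-substituted C2–O bond is slow, so cleavage of the triflate S–O bond by carbonate and base-induced oligomerisation of the alkyne can overtake the coupling. Fallback: a base-free Stille coupling. Alkyne 18 is converted (n-BuLi, then Bu3SnCl) into tributyl[(4-methoxyphenyl)ethynyl]stannane F4, which is coupled with triflate 17 using Pd(PPh3)4 and LiCl in 1,4-dioxane at 100 °C. No free alkyne and no base are present, so the slow insertion can be driven thermally; the route is rejoined at 19.

**Step 11.** Hydrogen bromide or the boron halide may add across the electron-rich diarylalkyne, or a neighbouring aryl ring may attack the acid-activated alkyne, while the three ethers cleave at different rates. Fallback: change from electrophilic to nucleophilic dealkylation. Heating 23 with NaSEt in DMF at 120–130 °C under argon removes the methyl groups by SN2 attack of thiolate at carbon and gives 24 directly, with no acid in the flask.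

**Step 12.** The oxidant may also attack the two other phenols (oxidative coupling), and hydride abstraction from C7 may be slow because ring A shields the C–H bond. Fallback: oxidise C7 before the phenols are freed. Base-mediated autoxidation of 23 (KOt-Bu, DMSO, O2, P(OEt)3, 25 °C) through the trityl-type anion gives the carbinol (4'-methoxy-3-[(4-methoxyphenyl)ethynyl]-4-methyl-[1,1'-biphenyl]-2-yl)(4-methoxyphenyl)(phenyl)methanol F5. BBr3 in CH2Cl2 then cleaves the three ethers and ionises the carbinol, and aqueous work-up releases the quinone methide, so the route is rejoined at 25 without passing through 24.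

## Further compounds

F1 | step 5 | (E)-pent-3-enoyl chloride | C/C=C/CC(Cl)=O
F2 | step 3 | ethyl 3-(4-methoxyphenyl)-3-phenylpropanoate (racemic) | CCOC(=O)CC(c1ccccc1)c1ccc(OC)cc1
F3 | step 3 | ethyl 2,2-dibromo-3-(4-methoxyphenyl)-3-phenylpropanoate (racemic) | CCOC(=O)C(Br)(Br)C(c1ccccc1)c1ccc(OC)cc1
F4 | step 7 | tributyl[(4-methoxyphenyl)ethynyl]stannane | CCCC[Sn](CCCC)(CCCC)C#Cc1ccc(OC)cc1
F0 | step 11 | none | none
F5 | step 12 | (4'-methoxy-3-[(4-methoxyphenyl)ethynyl]-4-methyl-[1,1'-biphenyl]-2-yl)(4-methoxyphenyl)(phenyl)methanol (racemic) | COc1ccc(cc1)C(O)(c1ccccc1)c1c(C#Cc2ccc(OC)cc2)c(C)ccc1-c1ccc(OC)cc1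
A1 | alternative 1 | di-O-methyl selaginellin A | Cc1ccc(-c2ccc(OC)cc2)c(C(=C2C=CC(=O)C=C2)c2ccccc2)c1C#Cc1ccc(OC)cc1
A2 | alternative 1 | 2-diazo-2-{4'-methoxy-3-[(4-methoxyphenyl)ethynyl]-4-methyl-[1,1'-biphenyl]-2-yl}-1-phenylethan-1-one | Cc1ccc(-c2ccc(OC)cc2)c(C(=[N+]=[N-])C(=O)c2ccccc2)c1C#Cc1ccc(OC)cc1
A3 | alternative 1 | 2-{4'-methoxy-3-[(4-methoxyphenyl)ethynyl]-4-methyl-[1,1'-biphenyl]-2-yl}-2-phenylethen-1-one (diarylketene) | Cc1ccc(-c2ccc(OC)cc2)c(C(=C=O)c2ccccc2)c1C#Cc1ccc(OC)cc1
A4 | alternative 1 | 1,4-benzoquinone | O=C1C=CC(=O)C=C1
A5 | alternative 2 | (3-hydroxy-4'-methoxy-4-methyl-[1,1'-biphenyl]-2-yl)(phenyl)methanone | Cc1ccc(-c2ccc(OC)cc2)c(C(=O)c2ccccc2)c1O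
A6 | alternative 2 | 1-phenyl-1,3-bis(trimethylsilyloxy)hexa-1,3-diene (geometry not specified) | CC=C(O[Si](C)(C)C)C=C(O[Si](C)(C)C)c1ccccc1
A7 | alternative 2 | 3,3-dimethoxy-1-(4-methoxyphenyl)propan-1-one | COc1ccc(cc1)C(=O)CC(OC)OC
A8 | alternative 3 | 4'-methoxy-2-[(4-methoxyphenyl)(phenyl)methyl]-3-[(4-methoxyphenyl)ethynyl]-4-methyl-1,1'-biphenyl (racemic) | Cc1ccc(-c2ccc(OC)cc2)c(C(c2ccccc2)c2ccc(OC)cc2)c1C#Cc1ccc(OC)cc1
A9 | alternative 3 | methyl 1,3-bis(4-methoxyphenyl)-1-phenylprop-2-yn-1-yl carbonate (racemic) | COC(=O)OC(C#Cc1ccc(OC)cc1)(c1ccccc1)c1ccc(OC)cc1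
A10 | alternative 3 | 2-[(1Z,3E)-6-(4-methoxyphenyl)-3-methylhexa-1,3-dien-5-yn-1-yl]-4,4,5,5-tetramethyl-1,3,2-dioxaborolane | COc1ccc(cc1)C#C/C=C(C)/C=C\B1OC(C)(C)C(C)(C)O1
A11 | alternative 3 | (4Z,6E)-1,3,9-tris(4-methoxyphenyl)-6-methyl-1-phenylnona-1,2,4,6-tetraen-8-yne (racemic allene) | COc1ccc(cc1)C(c1ccccc1)=C=C(c1ccc(OC)cc1)/C=C\C(C)=C\C#Cc1ccc(OC)cc1
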